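Remark on the chemistry: the SMILES is read as 3β-acetoxy, 5α-H, 8α-methyl (8β-H), 9α-hydroxy, 10β-methyl, i.e. (3S,5S,8R,9R,10S); labdane numbering is used throughout (C1–C10 decalin, C11–C12 chain, C13–C16 butenolide, C17 the methyl on C8) and α is the face opposite the C10 methyl.

## The problem

The target 22 is a trans-fused decalin. Ring A carries an equatorial 3β-acetate beside the quaternary C4 with its two methyls. Ring B carries the equatorial 8α-methyl beside a tertiary, axial 9α-hydroxyl, and C9 bears on its β face a two-carbon chain ending in an α-substituted butenolide (C13=C14, C16 carbonyl, C15 methylene). Of the five stereocentres (C3, C5, C8, C9, C10), C10 is quaternary and C9 is fully substituted and wedged between C10 and C8, so C9 is the hardest carbon to build. The centres can be made to control one another. C5 can direct an alkylation at C10. C5 and C10 together fix the ring fusion and, through a chair, C3. The axial C10 methyl distinguishes the two faces of C9. C8 is under thermodynamic control while C9 is a ketone, because the wrong epimer would place two methyls 1,3-diaxial. The butenolide (base, nucleophiles), the acetate (base, organometallics) and the tertiary alcohol, which is trans-diaxial to H-8 and so prone to acid dehydration, must appear late. The feature that opens the route is that the C3 carbinol is bonded to C4, and C4 with its two methyls hangs on C5. An isopropenyl group on C5 therefore becomes C4 with both methyls once a hydrogen atom is added to its CH2, leaving a tertiary radical exactly where the C3–C4 bond is needed. Ring B, with a methyl on the carbon next to a carbonyl carbon and an isopropenyl-bearing carbon across the ring, is the carvone skeleton.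

## Retrosynthesis

**Acetate and silyl ether.** The C3 O–acyl bond of 22 is cut to diol 21, and 21 is traced to the C3 silyl ether 20. Acylation is left to the end because every earlier C–C bond formation uses strong bases or organolithiums. The forward step only has to tell a secondary equatorial alcohol from a hindered tertiary one.

**Butenolide to silylfuran.** No skeletal bond is cut between 20 and 19. The lactone is traced to a 3-alkylfuran whose C16 carries a trimethylsilyl group. Attaching a finished butenolide would expose a base-sensitive Michael acceptor to carbanion chemistry. The furan is inert to that chemistry, and the silicon marks which α-carbon becomes the carbonyl. The forward reaction needs a peracid to attack ipso to silicon.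

**C12–C13.** Cutting this bond in 19 gives spiro-oxetane 14 and 3-lithio-2-(trimethylsilyl)furan 18, made through 17 from 3-bromofuran 15. The neighbouring cut C9–C11, adding the whole chain to ketone 11, would put carbon on the α face, since nucleophiles approach C9 anti to the C10 methyl. The cut C11–C12 would need a furylmethyl nucleophile that is awkward to make with the silyl group in place. The oxetane stores the C9–O configuration and offers an unhindered primary carbon to the aryllithium.

**C11–C12, the C9–O/C11–O pair and C9=C11.** Oxetane 14 is cut at C11–C12 to epoxide 13 and a sulfur ylide carbon. Epoxide 13 goes back to the exocyclic alkene 12, and 12 to ketone 11 by removing the methylene carbon. Carbon goes on first and oxygen is delivered second by an electrophilic reagent to the open α face. This reverses the facial outcome of a direct carbonyl addition and gives the 9α-oxygen. Ketone 11 has no functionality left in ring B other than the carbonyl and the equilibrated C8 methyl.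

**Ring B oxidation level.** Ketone 11 is traced to enone 9 (C7=C8) and, by removing the silyl group, to hydroxy enone 8. The forward sequence adds C8 as a stereocentre under thermodynamic control.

**C3–C4, the key cut.** Cutting C3–C4 in 8 gives the monocyclic keto aldehyde 7, with only two stereocentres. Cuts at C4–C5 or C1–C10 (annulation logic) would leave the C4 methyls and the C3 oxygen to be added to a finished ring. This cut brings both with the ring. The forward step must generate the tertiary C4 radical in the presence of an enone and an aldehyde, close six-membered, and place the new oxygen equatorial.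

**C1–C10 and the C10 methyl.** Aldehyde 7 comes from acetal 6. Acetal 6 comes from 6-methylcarvone 3 and bromide 4 by enolate alkylation, and 3 from (R)-carvone 1 and iodomethane. The methyl is introduced first so that the larger chain enters anti to the isopropenyl group. Carvone supplies C5, all ring B carbons, C17 and the latent C4.

## Roads not taken

**Alternative 1:** The C8–C17 bond is cut and the methyl carbon is delivered from the 9α-oxygen through a temporary silicon link. The bromomethylsilyl ether A1 of a Δ7-9α-carbinol is treated with Bu3SnH and an initiator. The α-silyl radical adds 5-exo to C8 and gives the cis-fused oxasilolane A2, after which protonolysis of the C–Si bond frees the methyl and the alcohol.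
- Merits: C17 is forced cis to the 9α-oxygen by the ring constraint, whatever the thermodynamics, and under neutral conditions. The method would work even if the wanted methyl were axial.
- Weak points: the 8α-methyl is equatorial, the epimer that equilibration next to a C9 ketone already gives. The tether therefore spends three operations on a centre that is otherwise free: silylation of a hindered tertiary alcohol, a tin-mediated closure and a protodesilylation. A1 also presupposes the tertiary 9α-alcohol with the chain on the β face, so the hardest centre must be made first, by carbon addition syn to the C10 methyl. The key step does nothing for ring A.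
- Comparison: the tether is better in the certainty of C8, which it sets kinetically. The chosen plan sets against this the 1,3-diaxial methyl–methyl penalty that makes the equilibrium one-sided, and a key step that builds ring A, C3 and C4. The tether is not shorter.

**Alternative 2:** The C8–C9 bond is cut. SmI2 (divalent samarium) reduces the α-bromo ketone A3, either bromide epimer, to a samarium enolate whose C8 adds to the C9 ketone. This closes ring B and gives the 9α-hydroxy-7-ketone A4 with the silylfuran chain already attached.
- Merits: the chain arrives as part of an acyclic ketone, so the methylenation, epoxidation and oxetane sequence of the chosen plan disappears. C8 and C9 are set in one mild step, and chelation of samarium between the enolate and ketone oxygens can direct it.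
- Weak points: A4 has a C7 carbonyl that the target lacks. Removing it from a β-hydroxy ketone invites retro-aldol cleavage and dehydration and costs at least two steps. The 9α configuration depends on which face of a ketone next to quaternary C10 the tethered enolate reaches. A3, with C3, C5 and an acyl-bearing quaternary C10 on one ring, is hardly simpler than the decalin.
- Comparison: this road is clearly shorter and more convergent in the side-chain endgame. The chosen plan sets against that two alkylations of carvone for C5 and C10, no surplus oxygen, and a ring A that arrives complete.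

**Alternative 3:** The bonds C1–C10 and C4–C5 are cut. Diene A6 adds to one C=C of quinone A5 under a chiral oxazaborolidinium triflimide and gives the cis-fused adduct A7.
- Merits: two C–C bonds, ring A and the quaternary C10 stereocentre form in one catalytic enantioselective step from achiral bulk materials. The C8 methyl and C9 carbonyl are in place from the start. A bicyclic core is reached in one step against four, with no dependence on the chiral pool.
- Weak points: A7 is cis-fused, has no methyls on C4, an enol ether where the C3 carbinol belongs and a C6 carbonyl that must be removed. Ring A then needs geminal methylation of a 3-ketone at C4 and not at C2, correction of the ring fusion through the C6 ketone (for angularly methylated decalones the equilibrium does not clearly favour trans), differentiation of the C6 and C9 carbonyls, and reduction at C3. The regiochemistry also needs the nucleophilic diene terminus to bond to the unsubstituted quinone carbon, which presumes activation through the carbonyl between the two methyl-bearing carbons, the more hindered one.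
- Comparison: this road wins on speed to a decalin and on catalytic asymmetric induction. The chosen plan sets against that a single ring closure which delivers C4 with both methyls, the 3β-oxygen and the trans fusion together, so no corrective steps follow on ring A.

Key step: step 4

## Route

Step 1
Reactants: 1 (R)-(−)-carvone
Product: 3 (5R)-2,6-dimethyl-5-(prop-1-en-2-yl)cyclohex-2-en-1-one (6-methylcarvone as C6 epimers), via lithium dienolate 2 (not isolated)
Conditions: LiN(iPr)2, THF, −78 °C; MeI, −78 → 0 °C
Reagents that add atoms: iodomethane, CI
Why: Kinetic α′-deprotonation at C6 gives the cross-conjugated dienolate 2, which is C-methylated (enolate alkylation); the C6 configuration does not matter because C6 is flattened again in step 2.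

Step 2
Reactants: 3 6-methylcarvone; 4 2-(2-bromoethyl)-1,3-dioxolane
Product: 6 (5S,6S)-6-[2-(1,3-dioxolan-2-yl)ethyl]-2,6-dimethyl-5-(prop-1-en-2-yl)cyclohex-2-en-1-one, via lithium enolate 5 (not isolated)
Conditions: LiN(iPr)2, THF, −78 °C; 4, DMPU, −78 °C → rt
Reagents that add atoms: none
Why: Enolate SN2 alkylation; the electrophile reaches planar C6 of 5 anti to the neighbouring isopropenyl group on C5 (1,2-induction), which sets the quaternary centre with the chain trans and the methyl cis to isopropenyl, and DMPU raises the reactivity toward the unactivated primary bromide.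

Step 3
Reactants: 6 the dioxolane of step 2
Product: 7 3-[(1S,6S)-1,3-dimethyl-2-oxo-6-(prop-1-en-2-yl)cyclohex-3-en-1-yl]propanal
Conditions: 1 M aq. HCl, THF, rt
Reagents that add atoms: water, O
Why: Acid-catalysed acetal hydrolysis; dilute acid at room temperature leaves the enone and the isopropenyl group untouched and no stereocentre is involved.

Step 4
Reactants: 7 the keto aldehyde of step 3
Product: 8 (4aS,6S,8aS)-6-hydroxy-2,5,5,8a-tetramethyl-4a,5,6,7,8,8a-hexahydronaphthalen-1(4H)-one (3β-hydroxy-11,12,13,14,15,16-hexanorlabd-7-en-9-one)
Conditions: Fe(acac)3 (0.3 equiv), PhSiH3, EtOH, 60 °C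
Reagents that add atoms: none
Why: Fe(acac)3 and PhSiH3 in ethanol form an iron hydride that transfers a hydrogen atom to the terminal CH2 of the isopropenyl group, which creates the second C4 methyl and the tertiary C4 radical in one event. The radical adds to the aldehyde carbon C3 in a 6-exo-trig closure of ring A, and the alkoxy radical is reduced by divalent iron and protonated by ethanol, which pulls the reversible addition forward and returns trivalent iron. The closest known reaction type is the iron-hydride hydrogen-atom-transfer reductive cyclisation of alkenes onto tethered ketones and aldehydes. C5 and C10 are already fixed with the chain and the isopropenyl group trans on ring B, so the new ring can only be trans-fused. C3 is the one new stereocentre: in the chair-like transition state the carbonyl oxygen lies pseudo-equatorial, clear of the axial hydrogens on C1 and C5, which gives the 3β-alcohol. The step needs hydrogen-atom transfer to the isopropenyl group and not to the enone; the electron-rich 1,1-disubstituted alkene is the better acceptor than the electron-poor trisubstituted enone, and the C4 radical can reach the enone or the C9 carbonyl only through a four-membered or 5-endo closure.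

Step 5
Reactants: 8 the hydroxy enone of step 4
Product: 9 3β-(tert-butyldimethylsilyloxy)-11,12,13,14,15,16-hexanorlabd-7-en-9-one
Conditions: TBSOTf, 2,6-lutidine, CH2Cl2, 0 °C
Reagents that add atoms: tert-butyldimethylsilyl trifluoromethanesulfonate, CC(C)(C)[Si](C)(C)OS(=O)(=O)C(F)(F)F
Why: Silylation of the hindered neopentyl-type alcohol with the silyl triflate; the enone has no α-hydrogen on the C10 side and C8 is sp2, so no silyl enol ether can form.

Step 6
Reactants: 9 the silyl ether enone
Product: 11 3β-(tert-butyldimethylsilyloxy)-8α-methyl-11,12,13,14,15,16-hexanorlabdan-9-one (8β-H), via 8β-methyl ketone 10 (not isolated)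
Conditions: H2 (1 atm), Pd/C, EtOAc, rt; then NaOMe, MeOH/THF, 50 °C
Reagents that add atoms: none
Why: Heterogeneous hydrogenation saturates C7=C8, most likely from the α face to give the axial methyl in 10; methoxide then equilibrates C8 through the C8–C9 enolate to the equatorial 8α-methyl epimer, because the axial methyl would be 1,3-diaxial to the C10 methyl.

Step 7
Reactants: 11 the saturated ketone
Product: 12 3β-(tert-butyldimethylsilyloxy)-8α-methyl-12,13,14,15,16-pentanorlabd-9(11)-ene
Conditions: Ph3PCH3Br, KOtBu, toluene, 100 °C
Reagents that add atoms: methyltriphenylphosphonium bromide, C[P+](c1ccccc1)(c1ccccc1)c1ccccc1.[Br-]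
Why: Wittig methylenation under the hot, alkoxide-based conditions used for α,α,α′-trisubstituted ketones; C8 is already the thermodynamic epimer, so enolisation by the basic ylide does no harm, and the silyl ether is inert.

Step 8
Reactants: 12 the exocyclic alkene
Product: 13 3β-(tert-butyldimethylsilyloxy)-9α,11-epoxy-8α-methyl-12,13,14,15,16-pentanorlabdane (spiro-epoxide, oxygen α)
Conditions: mCPBA, NaHCO3, CH2Cl2, 0 °C
Reagents that add atoms: 3-chloroperoxybenzoic acid, OOC(=O)c1cccc(Cl)c1
Why: Prilezhaev epoxidation; the peracid approaches C9=C11 from the α face, anti to the axial C10 methyl that screens the β face, so the oxygen becomes 9α (axial) and C11 stays β, and the buffer prevents acid rearrangement of the spiro-epoxide.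

Step 9
Reactants: 13 the spiro-epoxide
Product: 14 3β-(tert-butyldimethylsilyloxy)-9α,12-epoxy-8α-methyl-13,14,15,16-tetranorlabdane (spiro-oxetane, oxygen α on C9)
Conditions: Me3S(O)I, KOtBu, t-BuOH, 70 °C
Reagents that add atoms: trimethylsulfoxonium iodide, C[S+](C)(C)=O.[I-]
Why: Corey–Chaykovsky-type ring expansion of an epoxide to an oxetane: the ylide opens the epoxide at primary C11 by SN2 and the C9 alkoxide then displaces dimethyl sulfoxide from the new carbon C12 (4-exo-tet); the C9–O bond is never broken, so C9 keeps its configuration.

Step 10
Reactants: 15 3-bromofuran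
Product: 17 3-bromo-2-(trimethylsilyl)furan, via 3-bromo-2-lithiofuran 16 (not isolated)
Conditions: LiN(iPr)2, THF, −78 °C; Me3SiCl, −78 °C → rt
Reagents that add atoms: chlorotrimethylsilane, C[Si](C)(C)Cl
Why: The amide base removes the most acidic ring proton, H-2 between oxygen and bromine (directed ortho-lithiation), without bromine–lithium exchange, and the anion is silylated on carbon.

Step 11
Reactants: 17 3-bromo-2-(trimethylsilyl)furan; 14 the spiro-oxetane
Product: 19 3β-(tert-butyldimethylsilyloxy)-16-(trimethylsilyl)-15,16-epoxylabda-13(16),14-dien-9α-ol (8α-methyl), via 3-lithio-2-(trimethylsilyl)furan 18 (not isolated)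
Conditions: n-BuLi, THF, −78 °C; then 14, BF3·OEt2, −78 °C
Reagents that add atoms: none
Why: Bromine–lithium exchange gives 18, which is stable at −78 °C; the BF3-activated oxetane is opened at the unhindered primary C12 (organolithium/BF3 oxetane opening), which forms C12–C13 and releases the 9α-alkoxide without touching C9.

Step 12
Reactants: 19 the silylfuran alcohol
Product: 20 3β-(tert-butyldimethylsilyloxy)-9α-hydroxy-8α-methyllabd-13-en-16,15-olide
Conditions: CH3CO3H (in AcOH), NaOAc, CH2Cl2, 0 °C → rt
Reagents that add atoms: peracetic acid, CC(=O)OO
Why: Peracid oxidation of a 2-silylfuran to a butenolide: attack ipso to silicon at C16 is followed by a silyl shift to oxygen and loss of silicon, so the carbonyl appears at C16 and the double bond at C13=C14; the furan is the only oxidisable π-system present.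

Step 13
Reactants: 20 the silyl-protected lactone
Product: 21 3β,9α-dihydroxy-8α-methyllabd-13-en-16,15-olide
Conditions: HF·pyridine, THF, 0 °C → rt
Reagents that add atoms: none
Why: Fluoride-driven cleavage of the Si–O bond under non-basic conditions, which spares the butenolide from base-induced opening or double-bond migration and is mild enough for the tertiary alcohol.

Step 14
Reactants: 21 the diol
Product: 22 3β-acetoxy-9α-hydroxy-8α-methyllabd-13-en-16,15-olide, (3S,5S,8R,9R,10S)
Conditions: Ac2O, pyridine, DMAP, CH2Cl2, rt
Reagents that add atoms: acetic anhydride, CC(=O)OC(C)=O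
Why: DMAP-catalysed acylation; only the secondary equatorial 3β-hydroxyl reacts, the tertiary axial 9α-hydroxyl between C10 and C8 being inert under these conditions.

## Compound list

1 | (R)-(−)-carvone, (5R)-2-methyl-5-(prop-1-en-2-yl)cyclohex-2-en-1-one | CC(=C)[C@@H]1CC=C(C)C(=O)C1 | starting material
2 | kinetic lithium dienolate of 1 (O–Li on C1, C1=C6 and C2=C3) | CC(=C)[C@@H]1CC=C(C)C(O[Li])=C1 | intermediate
3 | (5R)-2,6-dimethyl-5-(prop-1-en-2-yl)cyclohex-2-en-1-one (6-methylcarvone, C6 epimers) | CC(=C)[C@@H]1CC=C(C)C(=O)C1C | intermediate
4 | 2-(2-bromoethyl)-1,3-dioxolane | BrCCC1OCCO1 | starting material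
5 | lithium dienolate of 3 (C6 planar) | CC(=C)[C@@H]1CC=C(C)C(O[Li])=C1C | intermediate
6 | (5S,6S)-6-[2-(1,3-dioxolan-2-yl)ethyl]-2,6-dimethyl-5-(prop-1-en-2-yl)cyclohex-2-en-1-one (chain trans to isopropenyl) | O1CCOC1CC[C@@]2(C)[C@@H](CC=C(C)C2=O)C(C)=C | intermediate
7 | 3-[(1S,6S)-1,3-dimethyl-2-oxo-6-(prop-1-en-2-yl)cyclohex-3-en-1-yl]propanal | O=CCC[C@@]1(C)[C@@H](CC=C(C)C1=O)C(C)=C | intermediate
8 | (4aS,6S,8aS)-6-hydroxy-2,5,5,8a-tetramethyl-4a,5,6,7,8,8a-hexahydronaphthalen-1(4H)-one (3β-OH, 5α-H, 10β-Me, Δ7, 9-oxo) | O[C@H]1CC[C@@]2(C)[C@@H](CC=C(C)C2=O)C1(C)C | intermediate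
9 | 3β-tert-butyldimethylsilyl ether of 8 | CC(C)(C)[Si](C)(C)O[C@H]1CC[C@@]2(C)[C@@H](CC=C(C)C2=O)C1(C)C | intermediate
10 | 3β-(tert-butyldimethylsilyloxy)-8β-methyl-11,12,13,14,15,16-hexanorlabdan-9-one (axial C8 methyl) | CC(C)(C)[Si](C)(C)O[C@H]1CC[C@@]2(C)[C@@H](CC[C@H](C)C2=O)C1(C)C | intermediate
11 | 3β-(tert-butyldimethylsilyloxy)-8α-methyl-11,12,13,14,15,16-hexanorlabdan-9-one (equatorial C8 methyl, 8β-H) | CC(C)(C)[Si](C)(C)O[C@H]1CC[C@@]2(C)[C@@H](CC[C@@H](C)C2=O)C1(C)C | intermediate
12 | 3β-(tert-butyldimethylsilyloxy)-8α-methyl-12,13,14,15,16-pentanorlabd-9(11)-ene | CC(C)(C)[Si](C)(C)O[C@H]1CC[C@@]2(C)[C@@H](CC[C@@H](C)C2=C)C1(C)C | intermediate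
13 | 3β-(tert-butyldimethylsilyloxy)-9α,11-epoxy-8α-methyl-12,13,14,15,16-pentanorlabdane | CC(C)(C)[Si](C)(C)O[C@H]1CC[C@@]2(C)[C@@H](CC[C@@H](C)[C@]2(O3)C3)C1(C)C | intermediate
14 | 3β-(tert-butyldimethylsilyloxy)-9α,12-epoxy-8α-methyl-13,14,15,16-tetranorlabdane (spiro-oxetane) | CC(C)(C)[Si](C)(C)O[C@H]1CC[C@@]2(C)[C@@H](CC[C@@H](C)[C@]2(O3)CC3)C1(C)C | intermediate
15 | 3-bromofuran | Brc1ccoc1 | starting material
16 | 3-bromo-2-lithiofuran | [Li]c1occc1Br | intermediate
17 | 3-bromo-2-(trimethylsilyl)furan | C[Si](C)(C)c1occc1Br | intermediate
18 | 3-lithio-2-(trimethylsilyl)furan | C[Si](C)(C)c1occc1[Li] | intermediate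
19 | 3β-(tert-butyldimethylsilyloxy)-16-(trimethylsilyl)-15,16-epoxylabda-13(16),14-dien-9α-ol (8α-methyl) | CC(C)(C)[Si](C)(C)O[C@H]1CC[C@@]2(C)[C@@H](CC[C@@H](C)[C@]2(O)CCc3ccoc3[Si](C)(C)C)C1(C)C | intermediate
20 | 3β-(tert-butyldimethylsilyloxy)-9α-hydroxy-8α-methyllabd-13-en-16,15-olide | CC(C)(C)[Si](C)(C)O[C@H]1CC[C@@]2(C)[C@@H](CC[C@@H](C)[C@]2(O)CCC3=CCOC3=O)C1(C)C | intermediate
21 | 3β,9α-dihydroxy-8α-methyllabd-13-en-16,15-olide | O[C@H]1CC[C@@]2(C)[C@@H](CC[C@@H](C)[C@]2(O)CCC3=CCOC3=O)C1(C)C | intermediate
22 | 3β-acetoxy-9α-hydroxy-8α-methyllabd-13-en-16,15-olide, (3S,5S,8R,9R,10S) | CC(=O)O[C@H]1CC[C@@]2(C)[C@@H](CC[C@@H](C)[C@]2(O)CCC2=CCOC2=O)C1(C)C | target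

## Step count and least certain steps

Total: 14 steps. Longest linear sequence: 13 steps (steps 1–9 and 11–14, from 1); step 10 is a one-step side branch from 15.

**Step 4 (key step).** The addition of the tertiary radical to the aldehyde is reversible, and the alkoxy radical next to a quaternary carbon fragments easily. If its reduction is slow, simple hydrogenation of the isopropenyl group takes over. The preference for the equatorial oxygen at C3 may also be incomplete. The fallback sets out from 7 and returns at 8. It changes the bond-forming event from a radical addition to a polar one. Hydrogen-atom transfer from a cobalt hydride is used, with (salen)CoCl [salen = N,N′-bis(3,5-di-tert-butylsalicylidene)ethane-1,2-diamine dianion], PhSiH3 and CrCl3. The C4 radical is captured by divalent chromium as the tertiary alkylchromium dichloride F1 (trivalent chromium). F1 adds to the aldehyde irreversibly through a chair, in the manner of a Nozaki–Hiyama–Kishi closure, again with the oxygen equatorial.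

**Step 2.** SN2 attack of a hindered, fully substituted enolate on an unactivated primary bromide is slow. Elimination of HBr from 4 and proton transfer can compete, and the anti selectivity falls as the temperature has to be raised. The fallback sets out from 3 and returns at 7. Enolate 5 is alkylated with allyl bromide, a far better electrophile with the same facial preference, to give the allyl ketone F2. RhCl(PPh3)3-catalysed hydroboration with catecholborane, selective for the monosubstituted alkene over the isopropenyl group and the ketone, followed by NaBO3 oxidation gives the primary alcohol F3. Dess–Martin oxidation then gives 7.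

**Step 8.** Facial discrimination by the small peracid may be only moderate, and the m-chlorobenzoic acid formed can rearrange the spiro-epoxide to a C9 aldehyde. The fallback sets out from 12 and returns at 13. Dihydroxylation with OsO4 (catalytic) and N-methylmorpholine N-oxide uses a much bulkier reagent on the same open α face and gives the 9α,11-diol F4. Selective tosylation of the primary hydroxyl gives the tosylate F5, which K2CO3 in methanol closes to 13 with retention at C9.

**Step 9.** Displacement at C11 is neopentyl-like, next to the fully substituted C9 and quaternary C10. With the weakly nucleophilic ylide in hot alkoxide, base-induced isomerisation of the epoxide to an allylic alcohol can take over. The fallback sets out from 13 and returns at 14. CH2=CHMgBr with catalytic CuI, a much stronger and non-basic nucleophile, opens the epoxide at C11 to the homoallylic alcohol F6. Ozonolysis with NaBH4 work-up gives the 1,3-diol F7. Monotosylation of the primary hydroxyl gives the tosylate F8, which closes to 14 with KOtBu.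

**Step 12.** The oxidised furan passes through species that are electrophilic at C13, and the neighbouring 9α-hydroxyl can intercept them in a five-membered ether closure. Protodesilylation by acetic acid before oxidation would also remove the regiocontrol. The fallback sets out from 19 and returns at 20. Singlet oxygen (O2, light, tetraphenylporphyrin, −78 °C) adds across the furan. Silicon migrates within the endoperoxide and fixes the carbonyl at C16, giving the 15-hydroxybutenolide F9 without any cationic centre at C13. NaBH4 reduces the masked C15 aldehyde, and the hydroxy acid relactonises to 20.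

## Further compounds

F1 | step 4 | dichloro{2-[(1R,2S)-2,4-dimethyl-3-oxo-2-(3-oxopropyl)cyclohex-4-en-1-yl]propan-2-yl}chromium (tertiary alkylchromium from 7) | O=CCC[C@@]1(C)[C@@H](CC=C(C)C1=O)C(C)(C)[Cr](Cl)Cl
F2 | step 2 | (5S,6S)-2,6-dimethyl-6-(prop-2-en-1-yl)-5-(prop-1-en-2-yl)cyclohex-2-en-1-one | C=CC[C@@]1(C)[C@@H](CC=C(C)C1=O)C(C)=C
F3 | step 2 | (5S,6S)-6-(3-hydroxypropyl)-2,6-dimethyl-5-(prop-1-en-2-yl)cyclohex-2-en-1-one | OCCC[C@@]1(C)[C@@H](CC=C(C)C1=O)C(C)=C
F4 | step 8 | 3β-(tert-butyldimethylsilyloxy)-8α-methyl-12,13,14,15,16-pentanorlabdane-9α,11-diol | CC(C)(C)[Si](C)(C)O[C@H]1CC[C@@]2(C)[C@@H](CC[C@@H](C)[C@]2(O)CO)C1(C)C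
F5 | step 8 | 11-O-p-toluenesulfonate of F4 | CC(C)(C)[Si](C)(C)O[C@H]1CC[C@@]2(C)[C@@H](CC[C@@H](C)[C@]2(O)COS(=O)(=O)c3ccc(C)cc3)C1(C)C
F6 | step 9 | 9β-allyl-3β-(tert-butyldimethylsilyloxy)-8α-methyl-11,12,13,14,15,16-hexanorlabdan-9α-ol | CC(C)(C)[Si](C)(C)O[C@H]1CC[C@@]2(C)[C@@H](CC[C@@H](C)[C@]2(O)CC=C)C1(C)C
F7 | step 9 | 3β-(tert-butyldimethylsilyloxy)-8α-methyl-13,14,15,16-tetranorlabdane-9α,12-diol | CC(C)(C)[Si](C)(C)O[C@H]1CC[C@@]2(C)[C@@H](CC[C@@H](C)[C@]2(O)CCO)C1(C)C
F8 | step 9 | 12-O-p-toluenesulfonate of F7 | CC(C)(C)[Si](C)(C)O[C@H]1CC[C@@]2(C)[C@@H](CC[C@@H](C)[C@]2(O)CCOS(=O)(=O)c3ccc(C)cc3)C1(C)C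
F9 | step 12 | 3β-(tert-butyldimethylsilyloxy)-9α,15-dihydroxy-8α-methyllabd-13-en-16,15-olide (C15 epimers) | CC(C)(C)[Si](C)(C)O[C@H]1CC[C@@]2(C)[C@@H](CC[C@@H](C)[C@]2(O)CCC3=CC(O)OC3=O)C1(C)C
A1 | alternative 1 | 9α-O-(bromomethyl)dimethylsilyl ether of the 3β-silyloxy Δ7-9-carbinol with a 2-(4-methoxybenzyloxy)ethyl chain on C9β | CC(C)(C)[Si](C)(C)O[C@H]1CC[C@@]2(C)[C@@H](CC=C[C@]2(O[Si](C)(C)CBr)CCOCc3ccc(OC)cc3)C1(C)C
A2 | alternative 1 | cis-fused oxasilolane with C17 α on C8 | CC(C)(C)[Si](C)(C)O[C@H]1CC[C@@]2(C)[C@@H](CC[C@@H](C[Si](C)(C)O3)[C@]23CCOCc4ccc(OC)cc4)C1(C)C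
A3 | alternative 2 | ring A bromo diketone (C9 ketone with silylfuran chain on C10, 3-bromo-2-oxobutyl on C5, either bromide epimer) | CC(C)(C)[Si](C)(C)O[C@H]1CC[C@@](C(=O)CCc2ccoc2[Si](C)(C)C)(C)[C@@H](CC(=O)C(C)Br)C1(C)C
A4 | alternative 2 | 9α-hydroxy-7-oxo trans-decalin with silylfuran chain | CC(C)(C)[Si](C)(C)O[C@H]1CC[C@@]2(C)[C@@H](CC(=O)[C@@H](C)[C@]2(O)CCc3ccoc3[Si](C)(C)C)C1(C)C
A5 | alternative 3 | 2,6-dimethyl-1,4-benzoquinone | CC1=CC(=O)C=C(C)C1=O
A6 | alternative 3 | 2-(triisopropylsilyloxy)buta-1,3-diene | C=CC(=C)O[Si](C(C)C)(C(C)C)C(C)C
A7 | alternative 3 | cis-fused silyl enol ether enedione adduct | CC(C)[Si](C(C)C)(C(C)C)OC1=CC[C@@]2(C)[C@H](C(=O)C=C(C)C2=O)C1
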